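**Retrosynthetic overview**
- The ten-membered carbocycle is closed last, by ring-closing metathesis at C4=C5 of a diene lactone that already carries the Z C1=C10 bond.
- The key bond is C8–O. The reliable C7–C8 Barbier union gives the 8α-alcohol, so the 8β-hydroxyl is made by SN2 displacement of the C8 triflate with nitrite, with the 9-acetate in place.
- C7–C8 comes from an indium Barbier reaction between an (R)-5-vinyl-3-(bromomethyl)butenolide and an α-acetoxy aldehyde; stereochemistry is relayed C6 to C7 to C8.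
- The butenolide (γ-lactone ring, formed first) comes from acylation of divinylcarbinol (C6–O bond) and a new enantioselective ring-closing metathesis that sets C6.
- The aldehyde comes from a (Z)-α-iodoenal (fixes the C1=C10 geometry), a Nozaki–Hiyama–Kishi coupling with (S)-glyceraldehyde acetonide (sets C9), acetylation and periodic acid cleavage.

Assumption: 4-methylpent-4-enal, (R)-2-methylbutanoic acid and (S)-glyceraldehyde acetonide are bought as such, and the ligand antipode of the step 9 catalyst that gives the R lactone (written here as 4R,5R) is found by experiment.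

**Step 1**
Reactants: 1 4-methylpent-4-enal; 2 (triphenylphosphoranylidene)acetaldehyde
Product: 3 (2E)-6-methylhepta-2,6-dienal
Conditions: toluene, 80 °C
Reagents that add atoms: none
Why: Wittig olefination with the stabilised formylmethylene ylide gives the E enal and adds the two carbons that become C10 and C14.

**Step 2**
Reactants: 3 (2E)-6-methylhepta-2,6-dienal
Product: 4 (2Z)-2-iodo-6-methylhepta-2,6-dienal
Conditions: I2, DMAP (0.2 equiv), K2CO3, THF/H2O 1:1, rt
Reagents that add atoms: iodine, II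
Why: Baylis–Hillman-type α-iodination (conjugate addition of DMAP, iodination of the enolate, loss of DMAP) gives the Z α-iodoenal with the chain cis to iodine, which fixes the later C2/C9 cis geometry of C1=C10.

**Step 3**
Reactants: 4 (2Z)-2-iodo-6-methylhepta-2,6-dienal
Product: 5 (2Z)-2-iodo-6-methylhepta-2,6-dien-1-ol
Conditions: NaBH4, CeCl3·7H2O, MeOH, 0 °C
Reagents that add atoms: none
Why: Luche reduction is 1,2-selective and leaves the vinyl iodide and the olefin geometry untouched.

**Step 4**
Reactants: 5 (2Z)-2-iodo-6-methylhepta-2,6-dien-1-ol; 6 (2R)-2-methylbutanoic acid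
Product: 7 (2Z)-2-iodo-6-methylhepta-2,6-dien-1-yl (2R)-2-methylbutanoate
Conditions: DIC, DMAP (cat.), CH2Cl2, 0 °C to rt
Reagents that add atoms: none
Why: Steglich esterification of the primary allylic alcohol installs the C14 ester under conditions too mild to epimerise the acid.

**Step 5**
Reactants: 7 (2Z)-2-iodo-6-methylhepta-2,6-dien-1-yl (2R)-2-methylbutanoate; 8 (4S)-2,2-dimethyl-1,3-dioxolane-4-carbaldehyde
Product: 9 (2Z)-2-[(R)-[(4S)-2,2-dimethyl-1,3-dioxolan-4-yl](hydroxy)methyl]-6-methylhepta-2,6-dien-1-yl (2R)-2-methylbutanoate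
Conditions: CrCl2 (4 equiv), NiCl2 (2 mol %), DMSO, rt
Reagents that add atoms: none
Why: Nozaki–Hiyama–Kishi coupling forms the alkenylchromium with retention of geometry and adds it under Felkin–Anh control, giving the anti adduct, which is the R carbinol (C9) from the S aldehyde.

**Step 6**
Reactants: 9 (2Z)-2-[(R)-[(4S)-2,2-dimethyl-1,3-dioxolan-4-yl](hydroxy)methyl]-6-methylhepta-2,6-dien-1-yl (2R)-2-methylbutanoate
Product: 10 (2Z)-2-[(R)-acetoxy[(4S)-2,2-dimethyl-1,3-dioxolan-4-yl]methyl]-6-methylhepta-2,6-dien-1-yl (2R)-2-methylbutanoate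
Conditions: Ac2O, pyridine, DMAP (cat.), CH2Cl2, 0 °C
Reagents that add atoms: acetic anhydride, CC(=O)OC(C)=O
Why: Acylation of the only free hydroxyl places the acetate on O9 with retention.

**Step 7**
Reactants: 10 (2Z)-2-[(R)-acetoxy[(4S)-2,2-dimethyl-1,3-dioxolan-4-yl]methyl]-6-methylhepta-2,6-dien-1-yl (2R)-2-methylbutanoate
Product: 11 (2Z)-2-[(1R)-1-acetoxy-2-oxoethyl]-6-methylhepta-2,6-dien-1-yl (2R)-2-methylbutanoate
Conditions: H5IO6, EtOAc, rt
Reagents that add atoms: none
Why: Periodic acid hydrolyses the terminal acetonide and cleaves the freed glycol in one pot (glycol cleavage), unmasking the C8 aldehyde without touching the acetate-bearing stereocentre.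

**Step 8**
Reactants: 12 penta-1,4-dien-3-ol; 13 2-(bromomethyl)prop-2-enoic acid
Product: 15 penta-1,4-dien-3-yl 2-(bromomethyl)prop-2-enoate, via acid chloride 14 (not isolated)
Conditions: (COCl)2, DMF (cat.), CH2Cl2, 0 °C; then 12, 2,6-lutidine, −20 °C
Reagents that add atoms: none
Why: Nucleophilic acyl substitution on the in situ acid chloride makes the C6–O bond of the future lactone, and the hindered base avoids SN2' attack on the bromomethyl acrylate.

**Step 9**
Reactants: 15 penta-1,4-dien-3-yl 2-(bromomethyl)prop-2-enoate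
Product: 16 (5R)-3-(bromomethyl)-5-ethenylfuran-2(5H)-one
Conditions: RuCl2(=CHPh)(PCy3)[(4R,5R)-1,3-bis(2-isopropylphenyl)-4,5-diphenylimidazolidin-2-ylidene] (5 mol %), CH2Cl2 (5 mM), ethylene (1 atm), 40 °C
Reagents that add atoms: none
Why: Proposed new method: enantioselective ring-closing metathesis that desymmetrises the two enantiotopic vinyl groups of an acrylate triene; under ethylene the ruthenium alkylidene exchanges quickly between the two vinyl groups, so the slow closure onto the electron-poor 1,1-disubstituted acrylate olefin is enantio-determining (Curtin–Hammett), and the geared N-aryl groups of the chiral carbene favour the ruthenacyclobutane that keeps the spectator vinyl group away from the ortho-isopropyl group, setting C6 as R while forming the butenolide; the closest known reactions are molybdenum- and ruthenium-catalysed asymmetric ring-closing metathesis of prochiral trienes to dihydrofurans and the racemic ring closure of acrylates to butenolides.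

**Step 10**
Reactants: 16 (5R)-3-(bromomethyl)-5-ethenylfuran-2(5H)-one; 11 (2Z)-2-[(1R)-1-acetoxy-2-oxoethyl]-6-methylhepta-2,6-dien-1-yl (2R)-2-methylbutanoate
Product: 17 (2Z)-2-[(1R,2R)-1-acetoxy-2-[(2R,3R)-2-ethenyl-4-methylidene-5-oxooxolan-3-yl]-2-hydroxyethyl]-6-methylhepta-2,6-dien-1-yl (2R)-2-methylbutanoate
Conditions: In powder, THF/H2O 3:1, rt
Reagents that add atoms: none
Why: In this indium Barbier allylation the allylindium reacts at its γ-carbon anti to the vinyl group (C7 trans to C6) through a chair Zimmerman–Traxler transition state with the aldehyde substituent equatorial, which gives the α-methylene lactone and the 8R (8α) alcohol.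

**Step 11**
Reactants: 17 (2Z)-2-[(1R,2R)-1-acetoxy-2-[(2R,3R)-2-ethenyl-4-methylidene-5-oxooxolan-3-yl]-2-hydroxyethyl]-6-methylhepta-2,6-dien-1-yl (2R)-2-methylbutanoate
Product: 20 (2Z)-2-[(1R,2S)-1-acetoxy-2-[(2R,3R)-2-ethenyl-4-methylidene-5-oxooxolan-3-yl]-2-hydroxyethyl]-6-methylhepta-2,6-dien-1-yl (2R)-2-methylbutanoate, via triflate 18 (not isolated), via nitrite ester 19 (not isolated)
Conditions: Tf2O, pyridine, CH2Cl2, −20 °C; then Bu4NNO2, MeCN, rt; aqueous work-up
Reagents that add atoms: tetrabutylammonium nitrite, CCCC[N+](CCCC)(CCCC)CCCC.[O-]N=O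
Why: In this Lattrell–Dax inversion the nitrite oxygen displaces the triflate by SN2 and the nitrite ester is hydrolysed on work-up, so the C8–O bond is made with inversion (8R to 8S) while the vicinal acetate stays on O9.

**Step 12**
Reactants: 20 (2Z)-2-[(1R,2S)-1-acetoxy-2-[(2R,3R)-2-ethenyl-4-methylidene-5-oxooxolan-3-yl]-2-hydroxyethyl]-6-methylhepta-2,6-dien-1-yl (2R)-2-methylbutanoate
Product: 21 [(3aR,4S,5R,6Z,10Z,11aR)-5-acetoxy-4-hydroxy-10-methyl-3-methylidene-2-oxo-2,3,3a,4,5,8,9,11a-octahydrocyclodeca[b]furan-6-yl]methyl (2R)-2-methylbutanoate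
Conditions: second-generation Hoveyda–Grubbs catalyst, RuCl2(H2IMes)(=CH-C6H4-2-OiPr) (10 mol %), toluene (1 mM), 80 °C
Reagents that add atoms: none
Why: Ring-closing metathesis starts at the vinyl group and closes onto the 1,1-disubstituted olefin; the ten-membered ring accepts only the ring-cis (Z) trisubstituted C4=C5 bond, and the existing Z C1=C10 bond preorganises the chain and is too hindered (two allylic acyloxy groups) to react itself.

**Compound list**
1 | 4-methylpent-4-enal | C=C(C)CCC=O | starting material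
2 | (triphenylphosphoranylidene)acetaldehyde | O=CC=P(c1ccccc1)(c1ccccc1)c1ccccc1 | starting material
3 | (2E)-6-methylhepta-2,6-dienal | C=C(C)CC/C=C/C=O | intermediate
4 | (2Z)-2-iodo-6-methylhepta-2,6-dienal | C=C(C)CC/C=C(\I)C=O | intermediate
5 | (2Z)-2-iodo-6-methylhepta-2,6-dien-1-ol | C=C(C)CC/C=C(\I)CO | intermediate
6 | (2R)-2-methylbutanoic acid | CC[C@@H](C)C(=O)O | starting material
7 | (2Z)-2-iodo-6-methylhepta-2,6-dien-1-yl (2R)-2-methylbutanoate | C=C(C)CC/C=C(\I)COC(=O)[C@H](C)CC | intermediate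
8 | (4S)-2,2-dimethyl-1,3-dioxolane-4-carbaldehyde | O=C[C@@H]1COC(C)(C)O1 | starting material
9 | (2Z)-2-[(R)-[(4S)-2,2-dimethyl-1,3-dioxolan-4-yl](hydroxy)methyl]-6-methylhepta-2,6-dien-1-yl (2R)-2-methylbutanoate | C=C(C)CC/C=C(/COC(=O)[C@H](C)CC)[C@@H](O)[C@@H]1COC(C)(C)O1 | intermediate
10 | (2Z)-2-[(R)-acetoxy[(4S)-2,2-dimethyl-1,3-dioxolan-4-yl]methyl]-6-methylhepta-2,6-dien-1-yl (2R)-2-methylbutanoate | C=C(C)CC/C=C(/COC(=O)[C@H](C)CC)[C@@H](OC(C)=O)[C@@H]1COC(C)(C)O1 | intermediate
11 | (2Z)-2-[(1R)-1-acetoxy-2-oxoethyl]-6-methylhepta-2,6-dien-1-yl (2R)-2-methylbutanoate | C=C(C)CC/C=C(/COC(=O)[C@H](C)CC)[C@@H](OC(C)=O)C=O | intermediate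
12 | penta-1,4-dien-3-ol | C=CC(O)C=C | starting material
13 | 2-(bromomethyl)prop-2-enoic acid | C=C(CBr)C(=O)O | starting material
14 | 2-(bromomethyl)prop-2-enoyl chloride | C=C(CBr)C(=O)Cl | intermediate
15 | penta-1,4-dien-3-yl 2-(bromomethyl)prop-2-enoate | C=CC(C=C)OC(=O)C(=C)CBr | intermediate
16 | (5R)-3-(bromomethyl)-5-ethenylfuran-2(5H)-one | C=C[C@H]1OC(=O)C(CBr)=C1 | intermediate
17 | (2Z)-2-[(1R,2R)-1-acetoxy-2-[(2R,3R)-2-ethenyl-4-methylidene-5-oxooxolan-3-yl]-2-hydroxyethyl]-6-methylhepta-2,6-dien-1-yl (2R)-2-methylbutanoate | C=C1C(=O)O[C@H](C=C)[C@H]1[C@@H](O)[C@H](OC(C)=O)/C(COC(=O)[C@H](C)CC)=C\CCC(C)=C | intermediate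
18 | (2Z)-2-[(1R,2R)-1-acetoxy-2-[(2R,3S)-2-ethenyl-4-methylidene-5-oxooxolan-3-yl]-2-[(trifluoromethanesulfonyl)oxy]ethyl]-6-methylhepta-2,6-dien-1-yl (2R)-2-methylbutanoate | C=C1C(=O)O[C@H](C=C)[C@H]1[C@@H](OS(=O)(=O)C(F)(F)F)[C@H](OC(C)=O)/C(COC(=O)[C@H](C)CC)=C\CCC(C)=C | intermediate
19 | (2Z)-2-[(1R,2S)-1-acetoxy-2-[(2R,3S)-2-ethenyl-4-methylidene-5-oxooxolan-3-yl]-2-(nitrosooxy)ethyl]-6-methylhepta-2,6-dien-1-yl (2R)-2-methylbutanoate | C=C1C(=O)O[C@H](C=C)[C@H]1[C@H](ON=O)[C@H](OC(C)=O)/C(COC(=O)[C@H](C)CC)=C\CCC(C)=C | intermediate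
20 | (2Z)-2-[(1R,2S)-1-acetoxy-2-[(2R,3R)-2-ethenyl-4-methylidene-5-oxooxolan-3-yl]-2-hydroxyethyl]-6-methylhepta-2,6-dien-1-yl (2R)-2-methylbutanoate | C=C1C(=O)O[C@H](C=C)[C@H]1[C@H](O)[C@H](OC(C)=O)/C(COC(=O)[C@H](C)CC)=C\CCC(C)=C | intermediate
21 | [(3aR,4S,5R,6Z,10Z,11aR)-5-acetoxy-4-hydroxy-10-methyl-3-methylidene-2-oxo-2,3,3a,4,5,8,9,11a-octahydrocyclodeca[b]furan-6-yl]methyl (2R)-2-methylbutanoate | C=C1C(=O)O[C@@H]2/C=C(/C)CC/C=C(/COC(=O)[C@H](C)CC)[C@@H](OC(C)=O)[C@@H](O)[C@@H]12 | target

**Step count**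
Total steps: 12. Longest linear sequence: 10 (steps 1 to 7, then 10, 11, 12).

**Three steps most likely to fail**

Step 9 (the proposed new enantioselective ring-closing metathesis). The risk is low enantioselectivity, because both prochiral olefins are unhindered vinyl groups. The fallback uses known chemistry and sets out from 15. Ring closure with the achiral second-generation Hoveyda–Grubbs catalyst gives the racemic lactone, that is 16 together with its enantiomer (5S)-3-(bromomethyl)-5-ethenylfuran-2(5H)-one F1. The two are separated by preparative supercritical-fluid chromatography on an amylose tris(3,5-dimethylphenylcarbamate) phase, and the route is rejoined at 16.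

Step 10 (Barbier union). Aldehyde 11 is an α-acetoxy β,γ-unsaturated aldehyde that can epimerise, and its Felkin preference opposes the chair preference of the reagent. Any 8S adduct formed is simply 20 and is carried on. The fallback sets out from 16. Stannylation with hexabutylditin and Pd2(dba)3 gives (5R)-5-ethenyl-3-[(tributylstannyl)methyl]furan-2(5H)-one F2. Addition of F2 to 11 with BF3·OEt2 in CH2Cl2 at −78 °C goes through an open antiperiplanar transition state, where the syn preference and Felkin control both lead to the 8S alcohol. This comes back to the route directly at 20, so step 11 is skipped.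

Step 11 (C8 inversion). The triflate may eliminate, or the neighbouring acetate may take part and scramble the acetate between O8 and O9. The fallback sets out from 17. A Mitsunobu reaction with chloroacetic acid, PPh3 and DIAD in toluene at 0 °C gives the inverted ester (2Z)-2-[(1R,2S)-1-acetoxy-2-(chloroacetoxy)-2-[(2R,3S)-2-ethenyl-4-methylidene-5-oxooxolan-3-yl]ethyl]-6-methylhepta-2,6-dien-1-yl (2R)-2-methylbutanoate F3. Thiourea with NaHCO3 in EtOH then removes the chloroacetyl group selectively in the presence of the acetate, and the route is rejoined at 20.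

**Further compounds**
F1 | step 9 | (5S)-3-(bromomethyl)-5-ethenylfuran-2(5H)-one | C=C[C@@H]1OC(=O)C(CBr)=C1
F2 | step 10 | (5R)-5-ethenyl-3-[(tributylstannyl)methyl]furan-2(5H)-one | C=C[C@H]1OC(=O)C(C[Sn](CCCC)(CCCC)CCCC)=C1
F3 | step 11 | (2Z)-2-[(1R,2S)-1-acetoxy-2-(chloroacetoxy)-2-[(2R,3S)-2-ethenyl-4-methylidene-5-oxooxolan-3-yl]ethyl]-6-methylhepta-2,6-dien-1-yl (2R)-2-methylbutanoate | C=C1C(=O)O[C@H](C=C)[C@H]1[C@H](OC(=O)CCl)[C@H](OC(C)=O)/C(COC(=O)[C@H](C)CC)=C\CCC(C)=C
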